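**Retrosynthetic overview**
1. Phylloflavan 15 is (+)-catechin (rings A, B, C; 2R,3S) acylated at O3 of ring C by (3S)-5-(3,4-dihydroxyphenyl)-3-hydroxypentanoic acid (ring D). The last step is a sixfold O-debenzylation of 14.
2. Enabling feature: the chain is a β-hydroxy ester, with carbinol C3 lying 1,3 to ester carbonyl C1 on O3 of ring C. The chain bond C2–C3 is therefore an acetate aldol bond. Because ring C carries no carbonyl, the acetate CH3 is the only usefully acidic C–H of the benzylated flavan.
3. Key disconnection: chain C2–C3 leads back to flavan-3-yl acetate 3 (used as a chiral titanium enolate) and 3-arylpropanal 7. The bond and the 3S centre arise in the same operation.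
4. Acetate 3 comes from (+)-catechin 1 (benzylation, acetylation). Aldehyde 7 comes from dihydrocaffeic acid 4 (benzylation, partial reduction). Titanium reagent 10 comes from CpTiCl3 8 and diacetone-D-glucose 9.
5. No ring is formed. Rings A, B and C, with C2 and C3, come intact from 1, and ring D comes from 4.

Key step: step 6

Remark on the chemistry: the target SMILES decodes as 2R,3S (2,3-trans, the (+)-catechin series) in ring C and 3S in the chain, and the route is laid out for exactly this stereoisomer. ODAG stands for 1,2:5,6-di-O-isopropylidene-α-D-glucofuranos-3-O-yl.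

Step 1
Reactants: 1 (+)-catechin
Product: 2 5,7,3',4'-tetra-O-benzyl-(+)-catechin
Conditions: BnBr (4.4 equiv), K2CO3 (5 equiv), DMF, Ar, 0 °C to rt
Reagents that add atoms: benzyl bromide, BrCc1ccccc1
Why: In this Williamson ether synthesis K2CO3 ionises only the four phenols and not the secondary C3 hydroxyl of ring C, so 2 should form with C2 and C3 untouched, while exclusion of air and the low temperature hold back C-benzylation of ring A and base-induced opening of ring C.

Step 2
Reactants: 2 5,7,3',4'-tetra-O-benzyl-(+)-catechin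
Product: 3 3-O-acetyl-5,7,3',4'-tetra-O-benzyl-(+)-catechin
Conditions: Ac2O, pyridine, DMAP (cat.), CH2Cl2, rt
Reagents that add atoms: acetic anhydride, CC(=O)OC(C)=O
Why: DMAP-catalysed O-acylation of the only free hydroxyl should be clean, and it keeps the 3S configuration because the C3–O bond is not broken.

Step 3
Reactants: 4 3-(3,4-dihydroxyphenyl)propanoic acid
Product: 5 benzyl 3-[3,4-bis(benzyloxy)phenyl]propanoate
Conditions: BnBr (3.5 equiv), K2CO3 (4 equiv), DMF, 60 °C
Reagents that add atoms: benzyl bromide, BrCc1ccccc1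
Why: Williamson etherification of both phenols and O-alkylation of the carboxylate should proceed in one pot, so that every protecting group of the route is of one kind.

Step 4
Reactants: 5 benzyl 3-[3,4-bis(benzyloxy)phenyl]propanoate
Product: 7 3-[3,4-bis(benzyloxy)phenyl]propanal, via aluminium hemiacetal 6 (not isolated)
Conditions: i-Bu2AlH (1.05 equiv), toluene, −78 °C; then 1 M HCl, −78 to 0 °C
Reagents that add atoms: none
Why: In this partial ester reduction with i-Bu2AlH the tetrahedral adduct 6 should persist at −78 °C and collapse to the aldehyde only on the acidic quench, when no hydride is left.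

Step 5
Reactants: 8 trichloro(cyclopentadienyl)titanium CpTiCl3; 9 1,2:5,6-di-O-isopropylidene-α-D-glucofuranose (2.0 equiv)
Product: 10 chloro(cyclopentadienyl)bis(ODAG)titanium CpTiCl(ODAG)2
Conditions: Et3N (2.1 equiv), Et2O, Ar, rt; filtration under Ar; kept as a stock solution in toluene
Reagents that add atoms: none
Why: Alcoholysis of two Ti–Cl bonds (ligand exchange at tetravalent titanium), driven by precipitation of the amine hydrochloride, should stop at the monochloride because the two bulky sugar alkoxides block the third substitution, and the stereocenters of the sugar are not touched.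

Step 6
Reactants: 3 3-O-acetyl-5,7,3',4'-tetra-O-benzyl-(+)-catechin; 7 3-[3,4-bis(benzyloxy)phenyl]propanal; 10 CpTiCl(ODAG)2
Product: 14 hexa-O-benzylphylloflavan = (2R,3S)-5,7-bis(benzyloxy)-2-[3,4-bis(benzyloxy)phenyl]chroman-3-yl (3S)-5-[3,4-bis(benzyloxy)phenyl]-3-hydroxypentanoate, via lithium enolate 11 (not isolated), via titanium enolate 12 (not isolated), via titanium aldolate 13 (not isolated)
Conditions: 3, LiN(i-Pr)2 (commercial solution, 1.05 equiv), Et2O–toluene, −78 °C; 10 (1.3 equiv), −78 to −30 °C; 7 (1.1 equiv), −78 °C; then H2O–THF, rt, filtration, chromatography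
Reagents that add atoms: none
Why: LiN(i-Pr)2 removes a proton from the acetate CH3 of 3 to give lithium enolate 11, chloride displacement at the tetravalent titanium of 10 converts it into the monomeric, weakly basic titanium enolate 12, and 12 binds the carbonyl oxygen of 7 and delivers its CH2 terminus to the aldehyde carbon through a closed six-membered transition state to give aldolate 13, which water cleaves to 14 with release of the sugar ligands. The closest known reaction type is the titanium–carbohydrate mediated enantioselective acetate aldol addition, established for enolates of simple alkyl acetates and of glycine esters with linear, branched and unsaturated aldehydes, and here it is only applied to a larger secondary alkyl acetate. No ring is closed in this step. The single new stereocenter, C3 of the pentanoate chain, is controlled by the two D-glucose-derived alkoxides on titanium, which shield one flank of the bound aldehyde so that the enolate attacks its Re face, and Re attack on an aldehyde of the type RCH2CH2CHO gives the 3S carbinol of the target. The remote stereocenters C2 and C3 of ring C, with ring B flanking the acyloxy group as in a trans-2-arylcycloalkyl ester, should exert only a weak bias on an unsubstituted enolate, so reagent control should decide, and C2 and C3 themselves are not touched. The step needs cross-addition rather than Claisen self-condensation, aldehyde enolisation or loss of the acyloxy group from ring C, and this is secured by complete enolisation before 7 is added, by the low basicity of 12, by the benzyl ethers on all six phenols and by the equatorial C3 acyloxy group of the 2,3-trans ring C, which has no antiperiplanar hydrogen at C2 or C4.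

Step 7
Reactants: 14 hexa-O-benzylphylloflavan
Product: 15 phylloflavan
Conditions: H2 (1 atm), Pd(OH)2/C, THF–MeOH, rt; filtration under Ar
Reagents that add atoms: none
Why: Catalytic hydrogenolysis should cleave the six aryl benzyl ethers, while the cyclic benzylic C2–O1 bond of ring C, the ester and the non-benzylic chain carbinol are of the kinds that persist under these neutral conditions in catechin 3-O-ester chemistry, so no stereocenter is touched.

**Compound list** (Cp is written as a sigma-bonded ring in the SMILES)
1 | (+)-catechin, (2R,3S)-2-(3,4-dihydroxyphenyl)chroman-3,5,7-triol | O[C@H]1Cc2c(O)cc(O)cc2O[C@@H]1c1ccc(O)c(O)c1 | starting material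
2 | 5,7,3',4'-tetra-O-benzyl-(+)-catechin, (2R,3S)-5,7-bis(benzyloxy)-2-[3,4-bis(benzyloxy)phenyl]chroman-3-ol | O[C@H]1Cc2c(OCc3ccccc3)cc(OCc3ccccc3)cc2O[C@@H]1c1ccc(OCc2ccccc2)c(OCc2ccccc2)c1 | intermediate
3 | 3-O-acetyl-5,7,3',4'-tetra-O-benzyl-(+)-catechin (2R,3S) | CC(=O)O[C@H]1Cc2c(OCc3ccccc3)cc(OCc3ccccc3)cc2O[C@@H]1c1ccc(OCc2ccccc2)c(OCc2ccccc2)c1 | intermediate
4 | 3-(3,4-dihydroxyphenyl)propanoic acid (dihydrocaffeic acid) | OC(=O)CCc1ccc(O)c(O)c1 | starting material
5 | benzyl 3-[3,4-bis(benzyloxy)phenyl]propanoate | O=C(CCc1ccc(OCc2ccccc2)c(OCc2ccccc2)c1)OCc1ccccc1 | intermediate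
6 | aluminium hemiacetal, {1-(benzyloxy)-3-[3,4-bis(benzyloxy)phenyl]propoxy}diisobutylaluminium (racemic at the hemiacetal carbon) | CC(C)C[Al](CC(C)C)OC(CCc1ccc(OCc2ccccc2)c(OCc2ccccc2)c1)OCc1ccccc1 | intermediate
7 | 3-[3,4-bis(benzyloxy)phenyl]propanal | O=CCCc1ccc(OCc2ccccc2)c(OCc2ccccc2)c1 | intermediate
8 | trichloro(cyclopentadienyl)titanium, CpTiCl3 | Cl[Ti](Cl)(Cl)C1C=CC=C1 | starting material
9 | 1,2:5,6-di-O-isopropylidene-α-D-glucofuranose (diacetone-D-glucose) | O[C@@H]1[C@H]2OC(C)(C)O[C@H]2O[C@@H]1[C@H]1COC(C)(C)O1 | starting material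
10 | chloro(cyclopentadienyl)bis(1,2:5,6-di-O-isopropylidene-α-D-glucofuranos-3-O-yl)titanium, CpTiCl(ODAG)2 | Cl[Ti](C1C=CC=C1)(O[C@@H]1[C@H]2OC(C)(C)O[C@H]2O[C@@H]1[C@H]1COC(C)(C)O1)O[C@@H]1[C@H]2OC(C)(C)O[C@H]2O[C@@H]1[C@H]1COC(C)(C)O1 | intermediate
11 | lithium enolate of 3 | C=C(O[Li])O[C@H]1Cc2c(OCc3ccccc3)cc(OCc3ccccc3)cc2O[C@@H]1c1ccc(OCc2ccccc2)c(OCc2ccccc2)c1 | intermediate
12 | titanium enolate of 3, CpTi(ODAG)2 bound to the enolate oxygen | C=C(O[Ti](C1C=CC=C1)(O[C@@H]1[C@H]2OC(C)(C)O[C@H]2O[C@@H]1[C@H]1COC(C)(C)O1)O[C@@H]1[C@H]2OC(C)(C)O[C@H]2O[C@@H]1[C@H]1COC(C)(C)O1)O[C@H]1Cc2c(OCc3ccccc3)cc(OCc3ccccc3)cc2O[C@@H]1c1ccc(OCc2ccccc2)c(OCc2ccccc2)c1 | intermediate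
13 | titanium aldolate, CpTi(ODAG)2 bound to the (3S) carbinol oxygen of 14 | O=C(C[C@@H](O[Ti](C1C=CC=C1)(O[C@@H]1[C@H]2OC(C)(C)O[C@H]2O[C@@H]1[C@H]1COC(C)(C)O1)O[C@@H]1[C@H]2OC(C)(C)O[C@H]2O[C@@H]1[C@H]1COC(C)(C)O1)CCc1ccc(OCc2ccccc2)c(OCc2ccccc2)c1)O[C@H]1Cc2c(OCc3ccccc3)cc(OCc3ccccc3)cc2O[C@@H]1c1ccc(OCc2ccccc2)c(OCc2ccccc2)c1 | intermediate
14 | hexa-O-benzylphylloflavan, (2R,3S)-5,7-bis(benzyloxy)-2-[3,4-bis(benzyloxy)phenyl]chroman-3-yl (3S)-5-[3,4-bis(benzyloxy)phenyl]-3-hydroxypentanoate | O=C(C[C@@H](O)CCc1ccc(OCc2ccccc2)c(OCc2ccccc2)c1)O[C@H]1Cc2c(OCc3ccccc3)cc(OCc3ccccc3)cc2O[C@@H]1c1ccc(OCc2ccccc2)c(OCc2ccccc2)c1 | intermediate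
15 | phylloflavan, (2R,3S)-2-(3,4-dihydroxyphenyl)-5,7-dihydroxychroman-3-yl (3S)-5-(3,4-dihydroxyphenyl)-3-hydroxypentanoate | O=C(C[C@@H](O)CCc1ccc(O)c(O)c1)O[C@H]1Cc2c(O)cc(O)cc2O[C@@H]1c1ccc(O)c(O)c1 | target

Total step count: 7.
Longest linear sequence: 4 steps (1, 2, 6, 7).

**Steps most likely to fail**

Risk 1, step 6.
- What may go wrong: Claisen self-condensation or ketene loss from the lithium enolate while the lithium-to-titanium exchange is driven at −30 °C. Incomplete exchange would let the lithium enolate add without facial control. A mismatched pull of the flavan stereocenters could also erode facial selectivity.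
- Fallback: keep the same bond formation but separate it from the stereocontrol. It sets out from 3 and 7.
- Acetate 3 is enolised with LiN(i-Pr)2 in THF at −78 °C to 11, and 7 is added at once. An NH4Cl quench should give the C3-epimeric aldol mixture F1.
- Oxidation with Dess–Martin periodinane in CH2Cl2 should merge both epimers into the β-keto ester F2.
- Noyori asymmetric hydrogenation of F2 with RuCl2[(S)-BINAP] (H2 under pressure, EtOH–CH2Cl2, 50 °C) should deliver the 3S carbinol. This follows the known sense in which the S ligand gives S-configured 3-hydroxy esters bearing a linear alkyl residue. Benzyl ethers are inert to this catalyst. The fallback comes back to the route at 14.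

Risk 2, step 4.
- What may go wrong: premature collapse of the tetrahedral adduct followed by over-reduction, or incomplete conversion if hydride is rationed.
- Fallback: replace the partial reduction by a full reduction and re-oxidation. It sets out from 5.
- LiAlH4 in THF at 0 °C should give 3-[3,4-bis(benzyloxy)phenyl]propan-1-ol F3.
- Parikh–Doering oxidation (SO3·pyridine, DMSO, Et3N, CH2Cl2, 0 °C) should then give the aldehyde, coming back to the route at 7.

Risk 3, step 7.
- What may go wrong: stalling at partly benzylated stages through fouling of the catalyst surface by the emerging polyphenol. Forcing the reaction could cause reductive opening of ring C at the benzylic C2–O1 bond. The catechols could also oxidise in air during filtration.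
- Fallback: give up heterogeneous catalysis and hydrogen altogether. It sets out from 14.
- BCl3 with an excess of pentamethylbenzene in CH2Cl2 at −78 °C, followed by a methanol quench, should cleave the six aryl benzyl ethers by Lewis-acid dealkylation.
- The benzyl cations are trapped by Friedel–Crafts alkylation of the scavenger instead of ring A. The low temperature should spare the ester, the carbinol and ring C.
- The fallback comes back to the route at 15 and makes no new compound F0.

**Further compounds**
F1 | step 6 | (2R,3S)-5,7-bis(benzyloxy)-2-[3,4-bis(benzyloxy)phenyl]chroman-3-yl 5-[3,4-bis(benzyloxy)phenyl]-3-hydroxypentanoate, mixture of epimers at chain C3 | O=C(CC(O)CCc1ccc(OCc2ccccc2)c(OCc2ccccc2)c1)O[C@H]1Cc2c(OCc3ccccc3)cc(OCc3ccccc3)cc2O[C@@H]1c1ccc(OCc2ccccc2)c(OCc2ccccc2)c1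
F2 | step 6 | (2R,3S)-5,7-bis(benzyloxy)-2-[3,4-bis(benzyloxy)phenyl]chroman-3-yl 5-[3,4-bis(benzyloxy)phenyl]-3-oxopentanoate | O=C(CC(=O)CCc1ccc(OCc2ccccc2)c(OCc2ccccc2)c1)O[C@H]1Cc2c(OCc3ccccc3)cc(OCc3ccccc3)cc2O[C@@H]1c1ccc(OCc2ccccc2)c(OCc2ccccc2)c1
F3 | step 4 | 3-[3,4-bis(benzyloxy)phenyl]propan-1-ol | OCCCc1ccc(OCc2ccccc2)c(OCc2ccccc2)c1
F0 | step 7 | none | none
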